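| setting | Saturday's | Tuesday's | Wednesday's | Thursday's |
|---|---|---|---|---|
| substrate | 1.0 mM | 1.0 mM (fed, over 1.5 min) | 1.0 mM | 1.0 mM |
| partner | 1.20 equiv (fed, over 1.5 min) | 1.20 equiv | 1.20 equiv (in portions, 2, over 1.5 min) | 1.20 equiv |
| free catalyst | 0.2 mol% | 0.2 mol% | 0.2 mol% | 0.2 mol% |
| second catalyst | 0.26 mol% | 0.26 mol% | 0.26 mol% | 0.26 mol% |
| time | 2.5 min | 2.5 min | 2.5 min | 2.5 min |
| remark | all else is in the flask from the start; the feed brings no volume worth counting | all else is in the flask from the start; the feed brings no volume worth counting | first portion at the start, last at 1.5 min | everything together at the start |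

* the flask that comes out highest in amount of target, in percent of the substrate charged, or "all alike" when all lie within 1.5 percentage points (Saturday's / Tuesday's / Wednesday's / Thursday's / all alike)
* target at the end, in percent of the substrate charged, Saturday's
* target at the end, in percent of the substrate charged, Tuesday's
* target at the end, in percent of the substrate charged, Wednesday's
* target at the end, in percent of the substrate charged, Thursday's

    open intermediate → side product (k1 = 0.28 s⁻¹)
    partner + catalyst intermediate → second catalyst + target (k2 = 34000 L mol⁻¹ s⁻¹)
    substrate + free catalyst → free catalyst + open intermediate (k3 = 74000 L mol⁻¹ s⁻¹)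
    second catalyst + open intermediate ⇌ catalyst intermediate (K4 = 1700 L mol⁻¹, k4 = 2.0 × 10⁵ L mol⁻¹ s⁻¹)

- The next run is a choice among four ways of putting in the same charges, and it hangs on what share of the open intermediate becomes target rather than side product: a selectivity.
- Second catalyst binds open intermediate, and the catalyst intermediate then falls back at the forward constant over the equilibrium constant, 118 s⁻¹, or goes on with partner.
- Those two exits balance at 3.46 mM: this is the crossover partner P*, the partner concentration at which catalyst intermediate goes on to target as fast as it falls back.
- The whole partner charge, 1.20 mM, lies below P*, so capture still climbs with partner and the partner concentration [P] is what a recipe changes.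
- With catalyst intermediate in steady state and second catalyst taken as free, open intermediate sees a pseudo-first-order capture constant κ = forward constant × [second catalyst] × [P]/(P* + [P]), and its share to target is s = κ/(κ + the side-product constant).
- With the whole partner charge present, as Tuesday's and Thursday's have it at the start, κ is 0.134 s⁻¹, less than the side-product constant 0.28 s⁻¹, so s is 32.4%.
- Substrate opens with a lifetime of 6.76 s, far shorter than the 1.5 min addition, so Saturday's feed has brought 0.0901 mM of partner after one lifetime, which gives κ = 0.0132 s⁻¹ and s = 4.50%.
- Wednesday's first portion, 0.600 mM, starts at s = 21.5%, and this reckoning stops there, with Tuesday's and Thursday's at one value.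
- The decision from this: partner is not fed but charged whole, and whether to feed substrate stays open.
- The forecast names Tuesday's, with 29.5% there and 27% for Thursday's, both below the 32.4% of the reckoning above, then 16% for Wednesday's and 5.2% for Saturday's; of Tuesday's it says: “capture is unsaturated”.
- Tuesday's comes out highest at 29.4%, above Thursday's 27.0%, Wednesday's 16.5% and Saturday's 4.78%, and its lead of 2.4 percentage points stands over the margin of 1.5 points. Tuesday's mean partner over the first 1.5 min was 1.08 mM, and with P* that gives κ = 0.123 s⁻¹ and s = 30.5%.
- In the neighbour of Saturday's with 0.065 mol% of second catalyst, a quarter of the recipe's, P* and the partner after one lifetime stand as before, so κ = 0.003299 s⁻¹ and s = 1.16%. That flask gives 1.38%.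

Its constants belong to no real substance; the flask was simulated.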